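**Retrosynthetic overview**
1. The strategy rests on the vicinal quaternary carbons C1 (Me, dienyl) and C6 (Et, CO2H; carboxyl carbon C10) of the cyclohexene C1–C2=C3(Me)–C4–C5–C6. Their bond is cut back to a δ-lactone C10(=O)–O–C3 whose silyl ketene acetal closes C1–C6 by [3,3] ring contraction, with O–C3 breaking and C2=C3 appearing.
2. The boat that this lactone enforces holds the C4–C5 tether eclipsed, and a trans-fused ring on C4–C5 cannot follow it. The lactone therefore goes through the key step monocyclic, with C4–CH2CO2tBu and C5–CH(Et)CO2Me arms. The cyclopentanone C4–C9–C8–C7–C5 is closed afterwards by Dieckmann condensation, C9 methylation, loss of CO2tBu and base equilibration of C7/C9.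
3. Lactone: C4 from an Evans alkylation, C3 from chelation-controlled addition of the (E,E,E)-trienyl Grignard to the methyl ketone, ring closure by intramolecular HWE, C5 by anti Michael addition of methyl butanoate enolate with ethylation at C6.
4. Trienyl iodide: propargyl alcohol, carboalumination/iodination, oxidation, Wittig, HWE.
5. Ring order: δ-lactone (temporary, step 12), cyclohexene (step 14), cyclopentanone (step 15).

Key step: step 14

Remark: C6 and C7 of the lactones and C7/C9 of the bicyclic compounds are carried as epimer mixtures (no stereo mark in the SMILES), because C6 becomes trigonal in step 14 and C7/C9 flank the C8 ketone; the all-trans cyclopentanone of the target is assumed to be the thermodynamic isomer reached in step 17.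

**Step 1**
Reactants: 1 prop-2-yn-1-ol
Product: 2 (E)-3-iodo-2-methylprop-2-en-1-ol
Conditions: Me3Al (3 equiv), Cp2ZrCl2 (0.25 equiv), CH2Cl2, 0 °C → rt; I2, THF, −30 → 0 °C; aq. K2CO3/Rochelle salt
Reagents that add atoms: trimethylaluminium C[Al](C)C; iodine II
Why: Negishi Zr-catalysed syn-carboalumination puts Me on the internal and Al on the terminal alkyne carbon, and iodinolysis with retention should give the (E)-iodoalkene (Me and I cis).

**Step 2**
Reactants: 2 (E)-3-iodo-2-methylprop-2-en-1-ol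
Product: 3 (E)-3-iodo-2-methylprop-2-enal
Conditions: activated MnO2, CH2Cl2, rt
Reagents that add atoms: none
Why: Allylic alcohol oxidation with MnO2 stops at the enal and leaves the vinyl iodide and the alkene geometry untouched.

**Step 3**
Reactants: 3 (E)-3-iodo-2-methylprop-2-enal; 4 2-(triphenyl-λ5-phosphanylidene)butanal
Product: 5 (2E,4E)-2-ethyl-5-iodo-4-methylpenta-2,4-dienal
Conditions: PhMe, 80 °C
Reagents that add atoms: none
Why: Wittig olefination with a stabilised formyl ylide is (E)-selective and should place CHO trans to the iodoalkenyl group, which fixes the later C1'=C2' geometry.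

**Step 4**
Reactants: 5 (2E,4E)-2-ethyl-5-iodo-4-methylpenta-2,4-dienal; 6 diethyl benzylphosphonate
Product: 7 [(1E,3E,5E)-3-ethyl-6-iodo-5-methylhexa-1,3,5-trien-1-yl]benzene
Conditions: 6, NaHMDS, THF, −78 → 0 °C; then 5
Reagents that add atoms: none
Why: Horner–Wadsworth–Emmons olefination with the benzylphosphonate anion should give the (E)-styrene; the dienal has no α-hydrogen to lose.

**Step 5**
Reactants: 8 (S)-4-benzyl-1,3-oxazolidin-2-one; 9 3-[(4-methoxybenzyl)oxy]propanoic acid
Product: 10 (4S)-4-benzyl-3-{3-[(4-methoxybenzyl)oxy]propanoyl}-1,3-oxazolidin-2-one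
Conditions: DCC, DMAP (cat.), CH2Cl2, 0 °C → rt
Reagents that add atoms: none
Why: Carbodiimide/DMAP N-acylation of the oxazolidinone (Steglich-type acyl transfer) installs the Evans auxiliary on the C3–C4–C5 unit.

**Step 6**
Reactants: 10 (4S)-4-benzyl-3-{3-[(4-methoxybenzyl)oxy]propanoyl}-1,3-oxazolidin-2-one
Product: 11 tert-butyl (3S)-4-[(4S)-4-benzyl-2-oxo-1,3-oxazolidin-3-yl]-3-{[(4-methoxybenzyl)oxy]methyl}-4-oxobutanoate
Conditions: NaHMDS, THF, −78 °C; BrCH2CO2tBu, −78 → −40 °C
Reagents that add atoms: tert-butyl bromoacetate CC(C)(C)OC(=O)CBr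
Why: Evans asymmetric alkylation: the chelated (Z)-sodium enolate is alkylated on the face opposite the benzyl group, which should set C4 as (S).

**Step 7**
Reactants: 11 tert-butyl (3S)-4-[(4S)-4-benzyl-2-oxo-1,3-oxazolidin-3-yl]-3-{[(4-methoxybenzyl)oxy]methyl}-4-oxobutanoate
Product: 12 tert-butyl (3S)-4-[methoxy(methyl)amino]-3-{[(4-methoxybenzyl)oxy]methyl}-4-oxobutanoate
Conditions: MeNH(OMe)·HCl, Me3Al, CH2Cl2, −10 °C → rt; cold 0.5 M HCl
Reagents that add atoms: N,O-dimethylhydroxylamine hydrochloride CNOC.Cl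
Why: Weinreb transamidation with the aluminium amide cleaves the exocyclic imide carbonyl, releases the auxiliary and leaves the tert-butyl ester and C4 untouched.

**Step 8**
Reactants: 12 tert-butyl (3S)-4-[methoxy(methyl)amino]-3-{[(4-methoxybenzyl)oxy]methyl}-4-oxobutanoate
Product: 13 tert-butyl (3S)-3-{[(4-methoxybenzyl)oxy]methyl}-4-oxopentanoate
Conditions: MeMgBr, THF, −20 → 0 °C; cold 0.5 M HCl
Reagents that add atoms: methylmagnesium bromide C[Mg]Br
Why: Weinreb ketone synthesis: the chelated tetrahedral intermediate prevents over-addition and shields the α-stereocentre until the cold quench; the tert-butyl ester is too hindered to react.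

**Step 9**
Reactants: 13 tert-butyl (3S)-3-{[(4-methoxybenzyl)oxy]methyl}-4-oxopentanoate; 7 [(1E,3E,5E)-3-ethyl-6-iodo-5-methylhexa-1,3,5-trien-1-yl]benzene
Product: 17 tert-butyl (3S,4R,5E,7E,9E)-4-{[(diethoxyphosphoryl)acetyl]oxy}-8-ethyl-3-{[(4-methoxybenzyl)oxy]methyl}-4,6-dimethyl-10-phenyldeca-5,7,9-trienoate, via trienyllithium 14 (not isolated), via trienylmagnesium bromide 15 (not isolated), via bromomagnesium alkoxide 16 (not isolated)
Conditions: 7, t-BuLi (2 equiv), Et2O, −78 °C; MgBr2·OEt2; add to 13 + MgBr2·OEt2 (2 equiv), CH2Cl2, −78 °C; then (EtO)2P(O)CH2COCl, −78 → 0 °C; pH 7 buffer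
Reagents that add atoms: (diethoxyphosphoryl)acetyl chloride CCOP(=O)(CC(=O)Cl)OCC
Why: Chelation-controlled Grignard addition (Cram cyclic model): Mg bridges the ketone and the β-OPMB oxygen, the trienyl group (geometry retained through I/Li exchange) adds anti to the C4 CH2CO2tBu arm and should set C3 (Me cis, trienyl trans to that arm); the alkoxide is acylated in situ before it can attack the tert-butyl ester.

**Step 10**
Reactants: 17 tert-butyl (3S,4R,5E,7E,9E)-4-{[(diethoxyphosphoryl)acetyl]oxy}-8-ethyl-3-{[(4-methoxybenzyl)oxy]methyl}-4,6-dimethyl-10-phenyldeca-5,7,9-trienoate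
Product: 18 tert-butyl (3S,4R,5E,7E,9E)-4-{[(diethoxyphosphoryl)acetyl]oxy}-8-ethyl-3-(hydroxymethyl)-4,6-dimethyl-10-phenyldeca-5,7,9-trienoate
Conditions: DDQ (1.3 equiv), CH2Cl2/pH 7 buffer, 0 °C
Reagents that add atoms: none
Why: Oxidative PMB ether cleavage (benzylic hydride abstraction, hydrolysis of the oxocarbenium ion) under cold, buffered conditions should free the primary alcohol without acid that would ionise the tertiary trienyl ester.

**Step 11**
Reactants: 18 tert-butyl (3S,4R,5E,7E,9E)-4-{[(diethoxyphosphoryl)acetyl]oxy}-8-ethyl-3-(hydroxymethyl)-4,6-dimethyl-10-phenyldeca-5,7,9-trienoate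
Product: 19 tert-butyl (3R,4R,5E,7E,9E)-4-{[(diethoxyphosphoryl)acetyl]oxy}-8-ethyl-3-formyl-4,6-dimethyl-10-phenyldeca-5,7,9-trienoate
Conditions: Dess–Martin periodinane, pyridine, CH2Cl2, 0 °C → rt; used at once
Reagents that add atoms: none
Why: Dess–Martin oxidation is near-neutral, so the β-acyloxy aldehyde with its α-stereocentre C4 should survive if used directly (the descriptor at C4 changes by priority only).

**Step 12**
Reactants: 19 tert-butyl (3R,4R,5E,7E,9E)-4-{[(diethoxyphosphoryl)acetyl]oxy}-8-ethyl-3-formyl-4,6-dimethyl-10-phenyldeca-5,7,9-trienoate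
Product: 20 tert-butyl {(2S,3S)-2-[(1E,3E,5E)-4-ethyl-2-methyl-6-phenylhexa-1,3,5-trien-1-yl]-2-methyl-6-oxo-3,6-dihydro-2H-pyran-3-yl}acetate
Conditions: LiCl, i-Pr2NEt, MeCN (high dilution), 0 °C → rt
Reagents that add atoms: none
Why: Intramolecular Horner–Wadsworth–Emmons reaction (Masamune–Roush conditions) closes the α,β-unsaturated δ-lactone; the ring enforces the (Z)-alkene and the mild base should spare C4.

**Step 13**
Reactants: 20 tert-butyl {(2S,3S)-2-[(1E,3E,5E)-4-ethyl-2-methyl-6-phenylhexa-1,3,5-trien-1-yl]-2-methyl-6-oxo-3,6-dihydro-2H-pyran-3-yl}acetate; 21 methyl butanoate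
Product: 24 methyl 2-{(2S,3S,4R)-3-(2-tert-butoxy-2-oxoethyl)-5-ethyl-2-[(1E,3E,5E)-4-ethyl-2-methyl-6-phenylhexa-1,3,5-trien-1-yl]-2-methyl-6-oxooxan-4-yl}butanoate (C6 and C7 epimer mixture), via lithium enolate of methyl butanoate 22 (not isolated), via lithium lactone enolate 23 (not isolated)
Conditions: 21, LDA, THF, −78 °C; 20, −78 °C; EtI, DMPU, −78 → −20 °C
Reagents that add atoms: iodoethane CCI
Why: Michael addition of the lithium ester enolate to the unsaturated δ-lactone should occur anti to the C4 arm and to the pseudo-axial C3 methyl, setting C5 trans to C4; the resulting lactone enolate is alkylated at C6 with EtI.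

**Step 14**
Reactants: 24 methyl 2-{(2S,3S,4R)-3-(2-tert-butoxy-2-oxoethyl)-5-ethyl-2-[(1E,3E,5E)-4-ethyl-2-methyl-6-phenylhexa-1,3,5-trien-1-yl]-2-methyl-6-oxooxan-4-yl}butanoate
Product: 27 ring-contracted acid (1-ethyl-2-methyl-2-dienyl-cyclohex-3-ene-1-carboxylic acid in ring-name numbering; dienyl cis to CO2H; C4 CH2CO2tBu and C5 CH(Et)CO2Me arms trans), via lactone trimethylsilyl ketene acetal 25 (not isolated), via trimethylsilyl ester 26 (not isolated)
Conditions: LiHMDS (1.5 equiv), THF, −78 °C; TMSCl–Et3N, −78 °C → rt; PhMe, 60 °C; aqueous work-up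
Reagents that add atoms: none
Why: LiHMDS removes the lactone α-proton at C6 (about 5 pK units more acidic than the α-positions of the two ester arms, to which HMDS hands protons back) and TMSCl traps the enolate as the cyclic ketene acetal 25, which undergoes the Ireland–Claisen [3,3] shift: C6–C1 forms while O–C3 breaks and C2=C3 appears. The closest known reaction type is the Ireland–Claisen ring contraction of δ-lactone silyl ketene acetals that carry an alkenyl group on the carbinol carbon, which gives cyclohex-3-enecarboxylic acids. The cyclohexene closes by this sigmatropic ring contraction through the boat that the two-atom C4–C5 tether enforces (a 2-oxabicyclo[2.2.2]octene-like transition state), not by a polar cyclisation. C6 is set by the face of the ketene acetal on which C3 holds the alkenyl group (the ketene acetal geometry is fixed by the ring), and C1 by the (E) geometry of C1=C2, which puts the methyl inside and the dienyl outside so that dienyl and CO2H end up cis. The step needs the [3,3] shift to outrun ionisation of the tertiary trienyl C3–O bond and base attack on the ester arms; the non-polar, weakly basic conditions and the thermodynamic choice of the lactone enolate should secure this, and the acyclic trans C4/C5 arms can follow the eclipsed tether where a trans-fused ring could not.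

**Step 15**
Reactants: 27 ring-contracted acid
Product: 28 trans-fused β-keto tert-butyl ester (cyclopentanone C4–C9H(CO2tBu)–C8(=O)–C7H(Et)–C5 on the cyclohexene acid; C7 and C9 epimer mixture)
Conditions: KOtBu (3.2 equiv), THF, 0 °C → rt; AcOH
Reagents that add atoms: none
Why: Dieckmann condensation: the C9 enolate of the tert-butyl ester arm attacks the methyl ester, the only direction that gives an enolisable β-keto ester, and the trans-diequatorial arms should close the trans-fused five-membered ring; the C10 carboxylate is a spectator.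

**Step 16**
Reactants: 28 trans-fused β-keto tert-butyl ester
Product: 29 C9-methylated β-keto tert-butyl ester (C9 bears Me and CO2tBu; C7 and C9 epimer mixture)
Conditions: KOtBu (2.05 equiv), THF, −20 °C; MeI (1.1 equiv), → 0 °C; AcOH
Reagents that add atoms: iodomethane CI
Why: C-alkylation of the β-keto ester enolate in the dianion; the enolate carbon is far more nucleophilic than the hindered C10 carboxylate, so one equivalent of MeI should go to C9.

**Step 17**
Reactants: 29 C9-methylated β-keto tert-butyl ester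
Product: 32 target acid CNP0268209.1, via bis(trimethylsilyl) ester 30 (not isolated), via β-keto diacid 31 (not isolated)
Conditions: TMSOTf, 2,6-lutidine, CH2Cl2, 0 °C; aq. NaH2PO4, then PhMe, 50 °C; DBU, rt
Reagents that add atoms: none
Why: Silyl triflate cleavage of the tert-butyl ester avoids protic acid that would protonate the diene; the β-keto acid decarboxylates on warming, and DBU equilibrates C7 and C9 (both α to the C8 ketone) to the all-trans isomer, Me trans to C3 and Et trans to C6.

**Compound list**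
1 | prop-2-yn-1-ol | C#CCO | starting material
2 | (E)-3-iodo-2-methylprop-2-en-1-ol | OC/C(C)=C/I | intermediate
3 | (E)-3-iodo-2-methylprop-2-enal | O=C/C(C)=C/I | intermediate
4 | 2-(triphenyl-λ5-phosphanylidene)butanal | CCC(C=O)=P(c1ccccc1)(c1ccccc1)c1ccccc1 | starting material
5 | (2E,4E)-2-ethyl-5-iodo-4-methylpenta-2,4-dienal | CCC(/C=O)=C\C(C)=C\I | intermediate
6 | diethyl benzylphosphonate | CCOP(=O)(Cc1ccccc1)OCC | starting material
7 | [(1E,3E,5E)-3-ethyl-6-iodo-5-methylhexa-1,3,5-trien-1-yl]benzene | CCC(/C=C/c1ccccc1)=C\C(C)=C\I | intermediate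
8 | (S)-4-benzyl-1,3-oxazolidin-2-one | O=C1N[C@@H](Cc2ccccc2)CO1 | starting material
9 | 3-[(4-methoxybenzyl)oxy]propanoic acid | COc1ccc(COCCC(=O)O)cc1 | starting material
10 | (4S)-4-benzyl-3-{3-[(4-methoxybenzyl)oxy]propanoyl}-1,3-oxazolidin-2-one | O=C1OC[C@H](Cc2ccccc2)N1C(=O)CCOCc3ccc(OC)cc3 | intermediate
11 | tert-butyl (3S)-4-[(4S)-4-benzyl-2-oxo-1,3-oxazolidin-3-yl]-3-{[(4-methoxybenzyl)oxy]methyl}-4-oxobutanoate | O=C1OC[C@H](Cc2ccccc2)N1C(=O)[C@@H](CC(=O)OC(C)(C)C)COCc3ccc(OC)cc3 | intermediate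
12 | tert-butyl (3S)-4-[methoxy(methyl)amino]-3-{[(4-methoxybenzyl)oxy]methyl}-4-oxobutanoate | CON(C)C(=O)[C@@H](CC(=O)OC(C)(C)C)COCc1ccc(OC)cc1 | intermediate
13 | tert-butyl (3S)-3-{[(4-methoxybenzyl)oxy]methyl}-4-oxopentanoate | CC(=O)[C@@H](CC(=O)OC(C)(C)C)COCc1ccc(OC)cc1 | intermediate
14 | trienyllithium, [(1E,3E,5E)-4-ethyl-2-methyl-6-phenylhexa-1,3,5-trien-1-yl]lithium | CCC(/C=C/c1ccccc1)=C\C(C)=C\[Li] | intermediate (not isolated)
15 | trienylmagnesium bromide | CCC(/C=C/c1ccccc1)=C\C(C)=C\[Mg]Br | intermediate (not isolated)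
16 | bromomagnesium alkoxide of the tertiary trienyl carbinol (C3 R, C4 S) | CCC(/C=C/c1ccccc1)=C\C(C)=C\[C@](O[Mg]Br)(C)[C@@H](CC(=O)OC(C)(C)C)COCc2ccc(OC)cc2 | intermediate (not isolated)
17 | tert-butyl (3S,4R,5E,7E,9E)-4-{[(diethoxyphosphoryl)acetyl]oxy}-8-ethyl-3-{[(4-methoxybenzyl)oxy]methyl}-4,6-dimethyl-10-phenyldeca-5,7,9-trienoate | CCC(/C=C/c1ccccc1)=C\C(C)=C\[C@](OC(=O)CP(=O)(OCC)OCC)(C)[C@@H](CC(=O)OC(C)(C)C)COCc2ccc(OC)cc2 | intermediate
18 | tert-butyl (3S,4R,5E,7E,9E)-4-{[(diethoxyphosphoryl)acetyl]oxy}-8-ethyl-3-(hydroxymethyl)-4,6-dimethyl-10-phenyldeca-5,7,9-trienoate | CCC(/C=C/c1ccccc1)=C\C(C)=C\[C@](OC(=O)CP(=O)(OCC)OCC)(C)[C@@H](CC(=O)OC(C)(C)C)CO | intermediate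
19 | tert-butyl (3R,4R,5E,7E,9E)-4-{[(diethoxyphosphoryl)acetyl]oxy}-8-ethyl-3-formyl-4,6-dimethyl-10-phenyldeca-5,7,9-trienoate | CCC(/C=C/c1ccccc1)=C\C(C)=C\[C@](OC(=O)CP(=O)(OCC)OCC)(C)[C@@H](CC(=O)OC(C)(C)C)C=O | intermediate
20 | tert-butyl {(2S,3S)-2-[(1E,3E,5E)-4-ethyl-2-methyl-6-phenylhexa-1,3,5-trien-1-yl]-2-methyl-6-oxo-3,6-dihydro-2H-pyran-3-yl}acetate | CCC(/C=C/c1ccccc1)=C\C(C)=C\[C@]2(C)[C@@H](CC(=O)OC(C)(C)C)C=CC(=O)O2 | intermediate
21 | methyl butanoate | CCCC(=O)OC | starting material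
22 | lithium enolate of methyl butanoate | CCC=C(OC)O[Li] | intermediate (not isolated)
23 | lithium enolate of the Michael adduct lactone (C6 unsubstituted) | CCC(/C=C/c1ccccc1)=C\C(C)=C\[C@]2(C)[C@@H](CC(=O)OC(C)(C)C)[C@H](C(CC)C(=O)OC)C=C(O[Li])O2 | intermediate (not isolated)
24 | methyl 2-{(2S,3S,4R)-3-(2-tert-butoxy-2-oxoethyl)-5-ethyl-2-[(1E,3E,5E)-4-ethyl-2-methyl-6-phenylhexa-1,3,5-trien-1-yl]-2-methyl-6-oxooxan-4-yl}butanoate; δ-lactone, C3 Me cis and trienyl trans to the C4 arm, C4 and C5 arms trans, C6/C7 epimer mixture | CCC(/C=C/c1ccccc1)=C\C(C)=C\[C@]2(C)[C@@H](CC(=O)OC(C)(C)C)[C@H](C(CC)C(=O)OC)C(CC)C(=O)O2 | intermediate (key-step precursor)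
25 | trimethylsilyl ketene acetal of lactone 24 | CCC(/C=C/c1ccccc1)=C\C(C)=C\[C@]2(C)[C@@H](CC(=O)OC(C)(C)C)[C@H](C(CC)C(=O)OC)C(CC)=C(O[Si](C)(C)C)O2 | intermediate (not isolated)
26 | trimethylsilyl ester of acid 27 | CCC(/C=C/c1ccccc1)=C\[C@@]2(C)C=C(C)[C@@H](CC(=O)OC(C)(C)C)[C@H](C(CC)C(=O)OC)[C@@]2(CC)C(=O)O[Si](C)(C)C | intermediate (not isolated)
27 | ring-contracted acid: cyclohexene C1(Me, (1E,3E)-2-ethyl-4-phenylbuta-1,3-dienyl)–C2=C3(Me)–C4(CH2CO2tBu)–C5(CH(Et)CO2Me)–C6(Et, CO2H); dienyl cis to CO2H, C6 Et cis to the C5 arm, C4/C5 arms trans; C7 epimer mixture | CCC(/C=C/c1ccccc1)=C\[C@@]2(C)C=C(C)[C@@H](CC(=O)OC(C)(C)C)[C@H](C(CC)C(=O)OC)[C@@]2(CC)C(=O)O | intermediate (key-step product)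
28 | trans-fused β-keto tert-butyl ester: 27 with the cyclopentanone C4–C9H(CO2tBu)–C8(=O)–C7H(Et)–C5 closed; C7/C9 epimer mixture | CCC(/C=C/c1ccccc1)=C\[C@@]2(C)C=C(C)[C@@H]3[C@H](C(CC)C(=O)C3C(=O)OC(C)(C)C)[C@@]2(CC)C(=O)O | intermediate
29 | C9-methylated β-keto tert-butyl ester (C9: Me, CO2tBu); C7/C9 epimer mixture | CCC(/C=C/c1ccccc1)=C\[C@@]2(C)C=C(C)[C@@H]3[C@H](C(CC)C(=O)C3(C)C(=O)OC(C)(C)C)[C@@]2(CC)C(=O)O | intermediate
30 | bis(trimethylsilyl) ester of diacid 31 | CCC(/C=C/c1ccccc1)=C\[C@@]2(C)C=C(C)[C@@H]3[C@H](C(CC)C(=O)C3(C)C(=O)O[Si](C)(C)C)[C@@]2(CC)C(=O)O[Si](C)(C)C | intermediate (not isolated)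
31 | β-keto diacid (C9: Me, CO2H) | CCC(/C=C/c1ccccc1)=C\[C@@]2(C)C=C(C)[C@@H]3[C@H](C(CC)C(=O)C3(C)C(=O)O)[C@@]2(CC)C(=O)O | intermediate (not isolated)
32 | target acid CNP0268209.1: trans-fused cyclohexene–cyclopentanone, all-trans C9-Me/C4/C5/C7-Et, C6 (Et, CO2H), C1 (Me, (1E,3E)-dienyl cis to CO2H) | CCC(/C=C/c1ccccc1)=C\[C@@]1(C)C=C(C)[C@@H]2[C@H]([C@H](CC)C(=O)[C@H]2C)[C@@]1(CC)C(=O)O | target

**Step count**
Total: 17 steps. Longest linear sequence: 13 steps (steps 5–17; the trienyl branch, steps 1–4 then 9–17, is equally long).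

**Steps most likely to fail**

1. Step 14 (key step). The base may also attack the two ester arms while the hindered tertiary C6–H is removed only slowly, so that the C9 enolate condenses on the methyl ester before silylation and too little lactone ketene acetal forms; ionisation of the tertiary trienyl C3–O bond then competes. The fallback makes the C6 enolate by conjugate addition instead of deprotonation. It sets out from 13: step 9 is run with 2-(diethoxyphosphoryl)butanoyl chloride to give the phosphonobutanoate F1, DDQ gives the primary alcohol F2, Dess–Martin oxidation gives the aldehyde F3, and the intramolecular HWE reaction gives the α-ethyl unsaturated lactone F4. Michael addition of 22 to F4, anti to the C4 arm, delivers the fully substituted lithium lactone enolate F5 regiospecifically, with no free base left over. TMSCl converts it into 25, where the route is rejoined (25 → 26 → 27).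

2. Step 9. Chelation control may erode if the ester carbonyl competes with the PMB ether for magnesium (poor facial selectivity at C3), the Grignard reagent may enolise the ketone, and the very hindered alkoxide may acylate incompletely. The fallback sets out from 13 and 15: the adduct is quenched and the tertiary alcohol F6 is isolated and freed from its C3 epimer by chromatography. It is then acylated with the small bromoacetyl bromide/pyridine to the bromoacetate F7, and a Michaelis–Becker reaction with sodium diethyl phosphite comes back to 17.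

3. Step 10. DDQ may attack the electron-rich phenyl triene (charge-transfer oxidation or cycloaddition) faster than it cleaves the PMB ether. The fallback removes the PMB group before the triene is present. It sets out from 13: DDQ gives the β-hydroxy ketone F8, which is used at once. Its chloromagnesium alkoxide (i-PrMgCl, −78 °C) takes up 15 through the tighter alkoxide chelate, with the same facial sense, to give the diol F9. TEMPO/PhI(OAc)2 oxidises only the primary alcohol to the hydroxy aldehyde F10. Ando (Z)-selective olefination with ethyl (diphenoxyphosphoryl)acetate gives the (Z)-enoate F11, which lactonises on gentle warming and comes back to the route at 20.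

**Further compounds**
F1 | step 14 | 2-(diethoxyphosphoryl)butanoate analogue of 17 (PMB ether) | CCC(/C=C/c1ccccc1)=C\C(C)=C\[C@](OC(=O)C(CC)P(=O)(OCC)OCC)(C)[C@@H](CC(=O)OC(C)(C)C)COCc2ccc(OC)cc2
F2 | step 14 | primary alcohol from F1 | CCC(/C=C/c1ccccc1)=C\C(C)=C\[C@](OC(=O)C(CC)P(=O)(OCC)OCC)(C)[C@@H](CC(=O)OC(C)(C)C)CO
F3 | step 14 | aldehyde from F2 | CCC(/C=C/c1ccccc1)=C\C(C)=C\[C@](OC(=O)C(CC)P(=O)(OCC)OCC)(C)[C@@H](CC(=O)OC(C)(C)C)C=O
F4 | step 14 | α-ethyl unsaturated δ-lactone (C6-ethyl analogue of 20) | CCC(/C=C/c1ccccc1)=C\C(C)=C\[C@]2(C)[C@@H](CC(=O)OC(C)(C)C)C=C(CC)C(=O)O2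
F5 | step 14 | lithium enolate of lactone 24 | CCC(/C=C/c1ccccc1)=C\C(C)=C\[C@]2(C)[C@@H](CC(=O)OC(C)(C)C)[C@H](C(CC)C(=O)OC)C(CC)=C(O[Li])O2
F6 | step 9 | tertiary trienyl alcohol (PMB ether; C3 R, C4 S) | CCC(/C=C/c1ccccc1)=C\C(C)=C\[C@](O)(C)[C@@H](CC(=O)OC(C)(C)C)COCc2ccc(OC)cc2
F7 | step 9 | bromoacetate of F6 | CCC(/C=C/c1ccccc1)=C\C(C)=C\[C@](OC(=O)CBr)(C)[C@@H](CC(=O)OC(C)(C)C)COCc2ccc(OC)cc2
F8 | step 10 | tert-butyl (3S)-3-(hydroxymethyl)-4-oxopentanoate | CC(=O)[C@@H](CC(=O)OC(C)(C)C)CO
F9 | step 10 | diol: tertiary trienyl carbinol with free C5 hydroxyl | CCC(/C=C/c1ccccc1)=C\C(C)=C\[C@](O)(C)[C@@H](CC(=O)OC(C)(C)C)CO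
F10 | step 10 | β-hydroxy aldehyde from F9 | CCC(/C=C/c1ccccc1)=C\C(C)=C\[C@](O)(C)[C@@H](CC(=O)OC(C)(C)C)C=O
F11 | step 10 | ethyl (Z)-enoate from F10 | CCC(/C=C/c1ccccc1)=C\C(C)=C\[C@](O)(C)[C@@H](CC(=O)OC(C)(C)C)/C=C\C(=O)OCC
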